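**Retrosynthetic overview**
- Feature: in the oxane ring (O1, C2–C6) the 3,4-dihydroxy-5-methoxyphenyl group at C2, the hydroxyl at C4 and the 2-(4-hydroxyphenyl)ethyl chain at C6 are all cis and equatorial, so H-2, H-4 and H-6 share one face. This is the pattern left when hydrogen is added to a single face of a flat 2,6-disubstituted 4H-pyran-4-one.
- Target 12 ⇐ tri-O-benzyl ether 11 (hydrogenolysis) ⇐ achiral pyranone 8 (dearomatising enantioselective ring hydrogenation that creates C2, C4 and C6 together).
- 8 ⇐ 1,3,5-triketone 6 (acid cyclodehydration, the only ring closure) ⇐ diketone 3 + aryl ester 5 (Claisen acylation of a diketone dianion).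
- 3 ⇐ acetylacetone 1 + benzylic chloride 2 (dianion alkylation); 5 ⇐ catechol ester 4 (double benzylation).
- Ring order: both benzene rings are bought; the pyranone ring is closed in step 4 and saturated in step 5.

Key step: step 5

Remark on the chemistry: which antipode of the carbene ligand reduces the face leading to (2S) cannot be predicted for this new substrate; (R,R)-SINpEt, 1,3-bis[(R)-1-(naphthalen-1-yl)ethyl]-4,5-dihydroimidazol-2-ylidene, is written and is exchanged for (S,S)-SINpEt if the first run gives the mirror-image series.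

Step 1
Reactants: 1 acetylacetone (pentane-2,4-dione); 2 4-(benzyloxy)benzyl chloride
Product: 3 6-[4-(benzyloxy)phenyl]hexane-2,4-dione
Conditions: LiN(i-Pr)2 (LDA, 2.1 equiv), THF, −78 to 0 °C; then 2, 0 °C to rt; aq. HCl work-up
Reagents that add atoms: none
Why: Alkylation of a 1,3-diketone dianion, in which the terminal carbanion is far more nucleophilic than the stabilised central carbon, so SN2 attack on the benzylic chloride should occur at the methyl terminus only.

Step 2
Reactants: 4 methyl 3,4-dihydroxy-5-methoxybenzoate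
Product: 5 methyl 3,4-bis(benzyloxy)-5-methoxybenzoate
Conditions: BnBr (2.4 equiv), K2CO3 (3 equiv), DMF, 60 °C
Reagents that add atoms: benzyl bromide BrCc1ccccc1
Why: Williamson ether synthesis, in which both phenoxides displace bromide from benzyl bromide while the methyl ester is untouched.

Step 3
Reactants: 3 6-[4-(benzyloxy)phenyl]hexane-2,4-dione; 5 methyl 3,4-bis(benzyloxy)-5-methoxybenzoate
Product: 6 1-[3,4-bis(benzyloxy)-5-methoxyphenyl]-7-[4-(benzyloxy)phenyl]heptane-1,3,5-trione
Conditions: 3 (2.2 equiv), LiN(i-Pr)2 (4.4 equiv), THF, −78 to 0 °C; then 5 (1.0 equiv), 0 °C to rt; aq. HCl work-up (excess 3 recovered)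
Reagents that add atoms: none
Why: Claisen condensation of a 1,3-diketone dianion with a non-enolisable ester, in which the second proton is removed kinetically from the methyl group rather than the more hindered C5 methylene, and the second equivalent of dianion converts the product into its unreactive dianion so that no further acylation follows.

Step 4
Reactants: 6 1-[3,4-bis(benzyloxy)-5-methoxyphenyl]-7-[4-(benzyloxy)phenyl]heptane-1,3,5-trione
Product: 8 2-[3,4-bis(benzyloxy)-5-methoxyphenyl]-6-{2-[4-(benzyloxy)phenyl]ethyl}-4H-pyran-4-one, via cyclic hemiketal 7 (not isolated)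
Conditions: TsOH·H2O (0.1 equiv), toluene, 80 °C, 4 Å molecular sieves
Reagents that add atoms: none
Why: Acid-catalysed cyclodehydration of a 1,3,5-triketone, in which the enol oxygen at C1 adds to the C5 carbonyl (6-exo-trig hemiketal 7) and loss of water gives the cross-conjugated 4-pyranone, catalytic sulfonic acid being too mild to cleave aryl benzyl ethers.

Step 5
Reactants: 8 2-[3,4-bis(benzyloxy)-5-methoxyphenyl]-6-{2-[4-(benzyloxy)phenyl]ethyl}-4H-pyran-4-one
Product: 11 (2S,4R,6S)-2-[3,4-bis(benzyloxy)-5-methoxyphenyl]-6-{2-[4-(benzyloxy)phenyl]ethyl}oxan-4-ol, via dihydropyranone 9 (not isolated), via cis-oxanone 10 (not isolated)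
Conditions: [Ru(cod)(2-methylallyl)2] (5 mol %), (R,R)-SINpEt·HBF4 (10 mol %), KOt-Bu (15 mol %), hexane, 70 °C; then 8, toluene, H2 (100 bar), 40 °C; then NaBH4, MeOH/THF, −20 °C on the crude product
Reagents that add atoms: none
Why: Proposed new method: a chiral Ru bis(carbene) hydride is expected to bind one enantiotopic face of the flat pyranone 8 and add H2 syn across the aryl-bearing C2=C3 enol-ether bond (this half of 8 is a flavone without its fused benzo ring) to give (S)-9, after which the C5=C6 bond and then the C4 ketone are reduced, three H2 in all forming the C–H bonds at C2, C3, C5, C6 and C4 and the carbinol O–H. The closest known reaction types are the Ru chiral-carbene hydrogenation of flavones and chromones to cis-flavan-4-ols and chromanols, and the racemic heterogeneous hydrogenation of 2,6-disubstituted 4-pyranones and 2,3-dihydropyran-4-ones to cis-2,6-oxan-4-ones and -4-ols. No ring is closed in this step; the existing O1/C2–C6 ring only passes from planar to chair. C2 is set by the ligand (choice between the two enantiotopic faces), C6 by the C2 centre because 9 should take hydrogen at C5=C6 on the face anti to its pseudo-equatorial aryl group (cis-10), and C4 by axial hydride delivery to the ketone of cis-10, from Ru–H and from the NaBH4 treatment that converts any remaining 10, giving the equatorial alcohol. The step needs enantiofacial selectivity in the first addition, which the strongly different flanking groups (aryl against 2-arylethyl) and the absence of any stereocentre that could mismatch should secure, and cis selectivity afterwards, which the all-equatorial (also thermodynamic) arrangement secures; the benzyl ethers should be inert to the homogeneous Ru catalyst.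

Step 6
Reactants: 11 (2S,4R,6S)-2-[3,4-bis(benzyloxy)-5-methoxyphenyl]-6-{2-[4-(benzyloxy)phenyl]ethyl}oxan-4-ol
Product: 12 5-[(2S,4R,6S)-4-hydroxy-6-[2-(4-hydroxyphenyl)ethyl]oxan-2-yl]-3-methoxybenzene-1,2-diol (target CNP0186008.1)
Conditions: H2 (1 atm), 20% Pd(OH)2 on carbon, degassed EtOAc, rt, stopped at full debenzylation
Reagents that add atoms: none
Why: Catalytic hydrogenolysis of aryl benzyl ethers, whose three O–CH2Ph bonds should be cleaved much faster than the ring C2–O bond of the 2-aryloxane in a neutral solvent at low pressure, and which touches no stereocentre.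

**Compound list**
1 | acetylacetone (pentane-2,4-dione) | CC(=O)CC(C)=O | starting material
2 | 4-(benzyloxy)benzyl chloride | ClCc1ccc(OCc2ccccc2)cc1 | starting material
3 | 6-[4-(benzyloxy)phenyl]hexane-2,4-dione | CC(=O)CC(=O)CCc1ccc(OCc2ccccc2)cc1 | intermediate
4 | methyl 3,4-dihydroxy-5-methoxybenzoate | COC(=O)c1cc(O)c(O)c(OC)c1 | starting material
5 | methyl 3,4-bis(benzyloxy)-5-methoxybenzoate | COC(=O)c1cc(OC)c(OCc2ccccc2)c(OCc2ccccc2)c1 | intermediate
6 | 1-[3,4-bis(benzyloxy)-5-methoxyphenyl]-7-[4-(benzyloxy)phenyl]heptane-1,3,5-trione | COc1cc(C(=O)CC(=O)CC(=O)CCc2ccc(OCc3ccccc3)cc2)cc(OCc2ccccc2)c1OCc1ccccc1 | intermediate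
7 | 6-[3,4-bis(benzyloxy)-5-methoxyphenyl]-2-{2-[4-(benzyloxy)phenyl]ethyl}-2-hydroxy-2,3-dihydro-4H-pyran-4-one (racemic cyclic hemiketal) | COc1cc(C2=CC(=O)CC(O)(CCc3ccc(OCc4ccccc4)cc3)O2)cc(OCc2ccccc2)c1OCc1ccccc1 | intermediate
8 | 2-[3,4-bis(benzyloxy)-5-methoxyphenyl]-6-{2-[4-(benzyloxy)phenyl]ethyl}-4H-pyran-4-one | O=C1C=C(c2cc(OC)c(OCc3ccccc3)c(OCc3ccccc3)c2)OC(CCc2ccc(OCc3ccccc3)cc2)=C1 | intermediate
9 | (S)-2-[3,4-bis(benzyloxy)-5-methoxyphenyl]-6-{2-[4-(benzyloxy)phenyl]ethyl}-2,3-dihydro-4H-pyran-4-one | COc1cc([C@@H]2CC(=O)C=C(CCc3ccc(OCc4ccccc4)cc3)O2)cc(OCc2ccccc2)c1OCc1ccccc1 | intermediate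
10 | (2S,6S)-2-[3,4-bis(benzyloxy)-5-methoxyphenyl]-6-{2-[4-(benzyloxy)phenyl]ethyl}oxan-4-one (cis) | COc1cc([C@@H]2CC(=O)C[C@H](CCc3ccc(OCc4ccccc4)cc3)O2)cc(OCc2ccccc2)c1OCc1ccccc1 | intermediate
11 | (2S,4R,6S)-2-[3,4-bis(benzyloxy)-5-methoxyphenyl]-6-{2-[4-(benzyloxy)phenyl]ethyl}oxan-4-ol (all-cis) | COc1cc([C@@H]2C[C@H](O)C[C@H](CCc3ccc(OCc4ccccc4)cc3)O2)cc(OCc2ccccc2)c1OCc1ccccc1 | intermediate
12 | 5-[(2S,4R,6S)-4-hydroxy-6-[2-(4-hydroxyphenyl)ethyl]oxan-2-yl]-3-methoxybenzene-1,2-diol | COc1cc([C@@H]2C[C@H](O)C[C@H](CCc3ccc(O)cc3)O2)cc(O)c1O | target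

**Total step count:** 6
**Longest linear sequence:** 5 steps (steps 1, 3, 4, 5, 6; the branch through step 2 is equally long)

**Steps most likely to fail**

1. Step 5 (bears the label "Proposed new method:"). The weakly aromatic pyranone may resist the homogeneous catalyst, the first hydrogen addition may show poor enantiofacial selectivity, or Ru particles formed by catalyst decay may reduce the arene rings.
Fallback by known chemistry (Prins cyclisation in place of ring hydrogenation), setting out from 2 and 5 and coming back at 11: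
   - Chloride 2 is converted with Mg in THF into 4-(benzyloxy)benzylmagnesium chloride F1.
   - F1 opens commercial (R)-2-allyloxirane at its CH2 terminus under CuI catalysis to give (S)-1-[4-(benzyloxy)phenyl]hex-5-en-3-ol F2.
   - Ester 5 is reduced with LiAlH4 to [3,4-bis(benzyloxy)-5-methoxyphenyl]methanol F3, which MnO2 oxidises to 3,4-bis(benzyloxy)-5-methoxybenzaldehyde F4.
   - Prins cyclisation of F2 with F4 (TFA, CH2Cl2, 0 °C) should give (2S,4R,6S)-2-[3,4-bis(benzyloxy)-5-methoxyphenyl]-6-{2-[4-(benzyloxy)phenyl]ethyl}oxan-4-yl trifluoroacetate F5. It should pass through a chair oxocarbenium ion with both side groups equatorial and equatorial capture at C4, the C6 centre coming unchanged from F2.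
   - K2CO3 in MeOH then frees 11.

2. Step 3. Enolisation may occur at the C5 methylene instead of the methyl group, or the acidic product may quench the dianion before acylation is complete.
Fallback (the two C–C bonds are made in the reverse order), setting out from 1 and 5 and coming back at 6:
   - The symmetrical dianion of 1 (LiN(i-Pr)2, THF), which has no regiochemical choice, is acylated with 5 to give 1-[3,4-bis(benzyloxy)-5-methoxyphenyl]hexane-1,3,5-trione F6.
   - The trianion of F6 (LiN(i-Pr)2, 3 equiv) is benzylated with 2 at its only terminal carbanion, the most basic site, to give 6.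

3. Step 6. Over-reduction may open the ring at the benzylic C2–O bond, or the catalyst may stall before the flanked benzyl groups are removed.
Fallback (Lewis-acid dealkylation in place of hydrogenolysis), setting out from 11 and coming back at 12:
   - BCl3 with pentamethylbenzene as benzyl-cation trap in CH2Cl2 at −78 °C should remove the three benzyl groups without any reducing agent.
   - At that temperature the aryl methyl ether and the ring ether should remain intact.
   - No new compound is made (F0).

**Further compounds**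
F1 | step 5 | 4-(benzyloxy)benzylmagnesium chloride | Cl[Mg]Cc1ccc(OCc2ccccc2)cc1
F2 | step 5 | (S)-1-[4-(benzyloxy)phenyl]hex-5-en-3-ol | C=CC[C@@H](O)CCc1ccc(OCc2ccccc2)cc1
F3 | step 5 | [3,4-bis(benzyloxy)-5-methoxyphenyl]methanol | COc1cc(CO)cc(OCc2ccccc2)c1OCc1ccccc1
F4 | step 5 | 3,4-bis(benzyloxy)-5-methoxybenzaldehyde | COc1cc(C=O)cc(OCc2ccccc2)c1OCc1ccccc1
F5 | step 5 | (2S,4R,6S)-2-[3,4-bis(benzyloxy)-5-methoxyphenyl]-6-{2-[4-(benzyloxy)phenyl]ethyl}oxan-4-yl trifluoroacetate | COc1cc([C@@H]2C[C@H](OC(=O)C(F)(F)F)C[C@H](CCc3ccc(OCc4ccccc4)cc3)O2)cc(OCc2ccccc2)c1OCc1ccccc1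
F6 | step 3 | 1-[3,4-bis(benzyloxy)-5-methoxyphenyl]hexane-1,3,5-trione | COc1cc(C(=O)CC(=O)CC(C)=O)cc(OCc2ccccc2)c1OCc1ccccc1
F0 | step 6 | none | none
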